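The angular dimethylpyran on ring A is disconnected at both of its aryl bonds, C8–C4 of the pyran and C7–O. A 3,5-dioxygenated benzyne (C7≡C8 of ring A) takes up 3-methylbut-2-enal by carbonyl [2+2] addition, benzoxete opening and oxa-6π closure, so the pyran is fused in one operation; the oxygen on C8a, next to C8, polarises the aryne and fixes the orientation. The precursor is an o-silylaryl triflate made from phloroglucinol. The chromene is acetylated and joined as its enaminone to a chromene-5,8-quinone (Nenitzescu benzofuran annulation); oxidative C–O closure forms the coumaronochromone, and a Claisen rearrangement sets the C6 prenyl and frees 5-OH.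

Key step: step 4

Remark: the target has no stereocentre; the final ring system is numbered as an isoflavone (ring A C5–C8a, pyranone O1–C4, ring B C1′–C6′), and intermediates are numbered as 2H-chromenes.

Step 1
Reactants: 1 phloroglucinol
Product: 2 3,5-bis(methoxymethoxy)phenol
Conditions: MOMCl (2 equiv), i-Pr2NEt, CH2Cl2/DMF, 0 °C → rt
Reagents that add atoms: chloromethyl methyl ether, COCCl
Why: Williamson-type O-alkylation of the phenol should give mainly the bis-ether at two equivalents, which is separated from mono- and tris-ethers by chromatography.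

Step 2
Reactants: 2 3,5-bis(methoxymethoxy)phenol
Product: 3 2-bromo-3,5-bis(methoxymethoxy)phenol
Conditions: NBS (1.0 equiv), i-Pr2NH (cat.), CH2Cl2, −78 → 0 °C
Reagents that add atoms: N-bromosuccinimide, O=C1CCC(=O)N1Br
Why: Amine-mediated electrophilic bromination of a phenol is ortho-selective, and the para position is shielded by two flanking OMOM groups.

Step 3
Reactants: 3 2-bromo-3,5-bis(methoxymethoxy)phenol
Product: 6 3,5-bis(methoxymethoxy)-2-(trimethylsilyl)phenyl trifluoromethanesulfonate, via silyl ether 4 (not isolated), via lithium silylphenoxide 5 (not isolated)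
Conditions: HMDS, THF, 65 °C, evaporate; n-BuLi, THF, −78 °C; Tf2O, −78 → 0 °C
Reagents that add atoms: hexamethyldisilazane, C[Si](C)(C)N[Si](C)(C)C; trifluoromethanesulfonic anhydride, O=S(=O)(OS(=O)(=O)C(F)(F)F)C(F)(F)F
Why: O-silylation, bromine–lithium exchange, 1,3-retro-Brook O→C silyl shift and triflation of the phenoxide form the standard one-pot route to o-(trimethylsilyl)aryl triflates, and OMOM groups tolerate n-BuLi at −78 °C.

Step 4
Reactants: 6 3,5-bis(methoxymethoxy)-2-(trimethylsilyl)phenyl trifluoromethanesulfonate, 7 3-methylbut-2-enal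
Product: 11 5,7-bis(methoxymethoxy)-2,2-dimethyl-2H-chromene, via aryne 8 (not isolated), via benzoxete 9 (not isolated), via o-quinone methide 10 (not isolated)
Conditions: CsF (3 equiv), 7 (5 equiv), MeCN, rt → 40 °C
Reagents that add atoms: none
Why: Fluoride-induced 1,2-elimination of 6 gives aryne 8; the carbonyl oxygen of 7 attacks the aryne carbon remote from the flanking OMOM group (future C7) and the incipient aryl anion on the OMOM-flanked carbon (future C8) collapses onto the carbonyl carbon, a stepwise formal [2+2] that closes the four-membered ring of benzoxete 9 by polar ring closure of the zwitterion. Thermal 4π-electrocyclic opening of 9 gives vinyl o-quinone methide 10, and a disrotatory oxa-6π electrocyclization closes the pyran ring and restores the arene. The closest known reaction type is the fluoride-mediated annulation of arynes with α,β-unsaturated aldehydes to 2H-chromenes (aryne insertion into a C=O π bond). No stereocentre is formed. The step needs regioselectivity on the unsymmetrical aryne, secured by the inductively withdrawing OMOM group on the carbon that becomes C8a, which distorts the aryne so that oxygen enters meta and carbon ortho to it. It also needs chemoselectivity for C=O over C=C and ene pathways, favoured by the nucleophilic carbonyl oxygen and the excess of 7.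

Step 5
Reactants: 11 5,7-bis(methoxymethoxy)-2,2-dimethyl-2H-chromene
Product: 13 1-[5,7-bis(methoxymethoxy)-2,2-dimethyl-2H-chromen-6-yl]ethan-1-one, via aryllithium 12 (not isolated)
Conditions: n-BuLi, TMEDA, THF, −20 → 0 °C; MeC(O)N(OMe)Me, −78 °C → rt; aq NH4Cl
Reagents that add atoms: N-methoxy-N-methylacetamide, CC(=O)N(C)OC
Why: Directed ortho-metalation should occur at C6, the only position flanked by two chelating OMOM groups (C8 has one OMOM and the hindered ring oxygen), and the Weinreb amide stops at the ketone through its chelated tetrahedral adduct.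

Step 6
Reactants: 13 1-[5,7-bis(methoxymethoxy)-2,2-dimethyl-2H-chromen-6-yl]ethan-1-one
Product: 14 1-(5,7-dihydroxy-2,2-dimethyl-2H-chromen-6-yl)ethan-1-one
Conditions: 2 M HCl, MeOH, 40 °C
Reagents that add atoms: none
Why: Acid-catalysed acetal exchange removes both MOM groups, which are activated by the ortho acetyl group, while the 2,2-dimethylchromene should survive dilute methanolic HCl.

Step 7
Reactants: 14 1-(5,7-dihydroxy-2,2-dimethyl-2H-chromen-6-yl)ethan-1-one, 15 3-chloro-3-methylbut-1-yne
Product: 16 1-{5-hydroxy-2,2-dimethyl-7-[(2-methylbut-3-yn-2-yl)oxy]-2H-chromen-6-yl}ethan-1-one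
Conditions: 15 (1.1 equiv), DBU, CuCl2 (cat.), MeCN, 0 °C
Reagents that add atoms: none
Why: Copper-catalysed propargylic etherification should take the C7 hydroxyl, because the C5 hydroxyl is held in the hydrogen-bonded chelate with the acetyl group and is peri-hindered by C4–H.

Step 8
Reactants: 16 1-{5-hydroxy-2,2-dimethyl-7-[(2-methylbut-3-yn-2-yl)oxy]-2H-chromen-6-yl}ethan-1-one
Product: 17 (E)-3-(dimethylamino)-1-{5-hydroxy-2,2-dimethyl-7-[(2-methylbut-3-yn-2-yl)oxy]-2H-chromen-6-yl}prop-2-en-1-one
Conditions: Me2NCH(OMe)2, toluene, 70 °C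
Reagents that add atoms: N,N-dimethylformamide dimethyl acetal, COC(OC)N(C)C
Why: Condensation of the methyl ketone with the amide acetal gives the (E)-enaminone, the temperature being kept below that needed for rearrangement of the aryl propargyl ether.

Step 9
Reactants: 18 catechol, 15 3-chloro-3-methylbut-1-yne
Product: 19 2-[(2-methylbut-3-yn-2-yl)oxy]phenol
Conditions: 18 (3 equiv), DBU, CuCl2 (cat.), MeCN, 0 °C
Reagents that add atoms: none
Why: The same copper-catalysed propargylic etherification is used, with excess catechol to limit bis-alkylation.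

Step 10
Reactants: 19 2-[(2-methylbut-3-yn-2-yl)oxy]phenol
Product: 20 2,2-dimethyl-2H-chromen-8-ol
Conditions: PhNEt2, 180 °C
Reagents that add atoms: none
Why: Aromatic propargyl Claisen rearrangement to the free ortho carbon, then 1,5-hydrogen shift and oxa-6π electrocyclization, should give the 2H-chromene with the second catechol oxygen left as the C8 phenol.

Step 11
Reactants: 20 2,2-dimethyl-2H-chromen-8-ol
Product: 21 2,2-dimethyl-2H-chromene-5,8-dione
Conditions: (KSO3)2NO (2.2 equiv), KH2PO4, H2O/acetone, rt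
Reagents that add atoms: potassium nitrosodisulfonate, [K+].[K+].[O-]S(=O)(=O)N([O])S(=O)(=O)[O-]
Why: Teuber oxidation of a phenol with a free para position gives the p-quinone, the new oxygen coming from the nitroxyl reagent.

Step 12
Reactants: 17 (E)-3-(dimethylamino)-1-{5-hydroxy-2,2-dimethyl-7-[(2-methylbut-3-yn-2-yl)oxy]-2H-chromen-6-yl}prop-2-en-1-one, 21 2,2-dimethyl-2H-chromene-5,8-dione
Product: 23 benzofuran-3-yl ketone (5-hydroxybenzofuran with a 2,2-dimethyl-2H-pyran fused at C6 (O) and C7 (CH=), acylated at C3 by the 5-hydroxy-2,2-dimethyl-7-[(2-methylbut-3-yn-2-yl)oxy]-2H-chromen-6-yl carbonyl group), via hydroquinone adduct 22 (not isolated)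
Conditions: 21 (1.05 equiv, slow addition), AcOH, CH2Cl2, rt
Reagents that add atoms: none
Why: In this Nenitzescu-type benzofuran synthesis the enaminone α-carbon adds to C6 of 21 (β to the more electrophilic C8 carbonyl, para to the ring-oxygen-bearing carbon), the adduct aromatises to hydroquinone 22, and the hydroxyl ortho to the new C–C bond displaces dimethylamine from the aminovinyl carbon (5-exo) while the ring A hydroxyl stays chelated to the ketone.

Step 13
Reactants: 23 benzofuran-3-yl ketone
Product: 24 coumaronochromone propargyl ether (target skeleton with H at C6 and a 5-O-(2-methylbut-3-yn-2-yl) ether; 5′-OH free)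
Conditions: DDQ (1.2 equiv), 1,4-dioxane, 80 °C
Reagents that add atoms: none
Why: Proposed new method: the ring A phenol of 23 should add reversibly to C2 of the 3-acylbenzofuran (6-endo oxa-Michael addition) to give a cyclic bis-O-acetal, from whose C2–H DDQ abstracts hydride (dioxocarbenium ion), and loss of the C3 proton then gives the aromatic pyranone; the closest known reaction type is the DDQ-mediated dehydrogenative cyclization of 2′-hydroxyisoflavones to coumaronochromones, which passes through the same acetal.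

Step 14
Reactants: 24 coumaronochromone propargyl ether
Product: 25 coumaronochromone 5-O-(2-methylbut-3-en-2-yl) ether
Conditions: H2 (1 atm), Pd/CaCO3 poisoned with Pb(OAc)2, quinoline, EtOAc, rt
Reagents that add atoms: none
Why: Semihydrogenation of the terminal alkyne over the lead-poisoned palladium catalyst should stop at the alkene and leave the conjugated, disubstituted chromene double bonds untouched.

Step 15
Reactants: 25 coumaronochromone 5-O-(2-methylbut-3-en-2-yl) ether
Product: 27 CNP0323631.0 (5,5′-dihydroxy-6-prenyl coumaronochromone with 2,2-dimethylpyran rings fused at C7(O)/C8 and at C4′(O)/C3′), via dienone 26 (not isolated)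
Conditions: PhNEt2, 130 °C
Reagents that add atoms: none
Why: Aromatic Claisen rearrangement ([3,3]) of the tertiary allyl aryl ether should transfer the allyl unit with inversion to C6, the only free ortho carbon, and tautomerisation of dienone 26 restores ring A as the hydrogen-bonded 5-OH compound.

Compound list
1 | phloroglucinol | Oc1cc(O)cc(O)c1 | starting material
2 | 3,5-bis(methoxymethoxy)phenol | COCOc1cc(O)cc(OCOC)c1 | intermediate
3 | 2-bromo-3,5-bis(methoxymethoxy)phenol | COCOc1cc(O)c(Br)c(OCOC)c1 | intermediate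
4 | [2-bromo-3,5-bis(methoxymethoxy)phenoxy]trimethylsilane | COCOc1cc(O[Si](C)(C)C)c(Br)c(OCOC)c1 | intermediate
5 | lithium 3,5-bis(methoxymethoxy)-2-(trimethylsilyl)phenoxide | [Li+].[O-]c1cc(OCOC)cc(OCOC)c1[Si](C)(C)C | intermediate
6 | 3,5-bis(methoxymethoxy)-2-(trimethylsilyl)phenyl trifluoromethanesulfonate | COCOc1cc(OS(=O)(=O)C(F)(F)F)c([Si](C)(C)C)c(OCOC)c1 | intermediate
7 | 3-methylbut-2-enal | CC(C)=CC=O | starting material
8 | 3,5-bis(methoxymethoxy)benzyne | COCOC1=CC#CC(OCOC)=C1 | intermediate
9 | 3,5-bis(methoxymethoxy)-2-(2-methylprop-1-en-1-yl)-2H-benzoxete | CC(C)=CC1Oc2cc(OCOC)cc(OCOC)c21 | intermediate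
10 | 3,5-bis(methoxymethoxy)-6-(3-methylbut-2-en-1-ylidene)cyclohexa-2,4-dien-1-one | CC(C)=CC=C1C(=O)C=C(OCOC)C=C1OCOC | intermediate
11 | 5,7-bis(methoxymethoxy)-2,2-dimethyl-2H-chromene | CC1(C)C=Cc2c(OCOC)cc(OCOC)cc2O1 | intermediate
12 | [5,7-bis(methoxymethoxy)-2,2-dimethyl-2H-chromen-6-yl]lithium | [Li]c1c(OCOC)cc2OC(C)(C)C=Cc2c1OCOC | intermediate
13 | 1-[5,7-bis(methoxymethoxy)-2,2-dimethyl-2H-chromen-6-yl]ethan-1-one | CC(=O)c1c(OCOC)cc2OC(C)(C)C=Cc2c1OCOC | intermediate
14 | 1-(5,7-dihydroxy-2,2-dimethyl-2H-chromen-6-yl)ethan-1-one | CC(=O)c1c(O)cc2OC(C)(C)C=Cc2c1O | intermediate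
15 | 3-chloro-3-methylbut-1-yne | CC(C)(Cl)C#C | starting material
16 | 1-{5-hydroxy-2,2-dimethyl-7-[(2-methylbut-3-yn-2-yl)oxy]-2H-chromen-6-yl}ethan-1-one | CC(=O)c1c(OC(C)(C)C#C)cc2OC(C)(C)C=Cc2c1O | intermediate
17 | (E)-3-(dimethylamino)-1-{5-hydroxy-2,2-dimethyl-7-[(2-methylbut-3-yn-2-yl)oxy]-2H-chromen-6-yl}prop-2-en-1-one | CN(C)/C=C/C(=O)c1c(OC(C)(C)C#C)cc2OC(C)(C)C=Cc2c1O | intermediate
18 | catechol | Oc1ccccc1O | starting material
19 | 2-[(2-methylbut-3-yn-2-yl)oxy]phenol | C#CC(C)(C)Oc1ccccc1O | intermediate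
20 | 2,2-dimethyl-2H-chromen-8-ol | CC1(C)C=Cc2cccc(O)c2O1 | intermediate
21 | 2,2-dimethyl-2H-chromene-5,8-dione | CC1(C)C=CC2=C(O1)C(=O)C=CC2=O | intermediate
22 | 2-(5,8-dihydroxy-2,2-dimethyl-2H-chromen-6-yl)-3-(dimethylamino)-1-{5-hydroxy-2,2-dimethyl-7-[(2-methylbut-3-yn-2-yl)oxy]-2H-chromen-6-yl}prop-2-en-1-one | CN(C)C=C(c1cc(O)c2OC(C)(C)C=Cc2c1O)C(=O)c1c(OC(C)(C)C#C)cc2OC(C)(C)C=Cc2c1O | intermediate
23 | benzofuran-3-yl ketone (5-hydroxy, pyran-fused benzofuran acylated at C3 by the ring A aroyl group) | O=C(c1coc2c1cc(O)c1OC(C)(C)C=Cc12)c1c(OC(C)(C)C#C)cc2OC(C)(C)C=Cc2c1O | intermediate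
24 | coumaronochromone 5-O-(2-methylbut-3-yn-2-yl) ether, H at C6 | C#CC(C)(C)Oc1cc2c(c3oc4oc5c6c(c(O)cc5c4c(=O)c13)OC(C)(C)C=C6)C=CC(C)(C)O2 | intermediate
25 | coumaronochromone 5-O-(2-methylbut-3-en-2-yl) ether, H at C6 | C=CC(C)(C)Oc1cc2c(c3oc4oc5c6c(c(O)cc5c4c(=O)c13)OC(C)(C)C=C6)C=CC(C)(C)O2 | intermediate
26 | C6-prenylated ring A cyclohexadienone (C5 keto tautomer of the target) | CC(C)=CCC1C(=O)C2=C(OC3=C(C2=O)c2cc(O)c4c(c2O3)C=CC(C)(C)O4)C2=C1OC(C)(C)C=C2 | intermediate
27 | CNP0323631.0 | CC(C)=CCc1c2c(c3oc4oc5c6c(c(O)cc5c4c(=O)c3c1O)OC(C)(C)C=C6)C=CC(C)(C)O2 | target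

Total step count: 15. Longest linear sequence: 12 steps (steps 1–8 and 12–15); steps 9–11 make the quinone in a separate branch.

Steps most likely to fail

Step 13 (proposed method). DDQ may oxidise the electron-rich hydroxybenzofuran ring instead of dehydrogenating the cyclic acetal, or the oxa-Michael pre-equilibrium may be too unfavourable to feed the oxidation. The fallback is redox-neutral and uses known reactions. It sets out from 16, whose chelated hydroxyl is protected (MOMCl, i-Pr2NEt) to give 1-{5-(methoxymethoxy)-2,2-dimethyl-7-[(2-methylbut-3-yn-2-yl)oxy]-2H-chromen-6-yl}ethan-1-one F1. NaH/CS2 followed by MeI converts the methyl ketone into the α-oxo ketene dithioacetal F2. CuBr2/BF3·OEt2-mediated annulation of F2 with quinone 21 (addition to C6, closure by the ortho hydroxyl, loss of methanethiol) gives the 2-(methylsulfanyl)benzofuran-3-yl ketone F3. HCl/MeOH frees the ring A phenol to give the 2-(methylsulfanyl)benzofuran-3-yl ketone with free ring A hydroxyl F4. K2CO3 in DMF then closes the pyranone by intramolecular addition–elimination at the thio-substituted carbon, and the route is rejoined at 24.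

Step 4 (key step). The aryne may be consumed by ene reaction with the allylic methyl groups or by [2+2] addition at C=C, or the o-quinone methide may be intercepted by a second aldehyde before it cyclises. The fallback keeps the aryne as the source of both aryl bonds but builds the pyran stepwise. It sets out from 6: CsF in DMF gives formal [2+2] insertion of the aryne into the formamide C=O, and aqueous work-up gives 2-hydroxy-4,6-bis(methoxymethoxy)benzaldehyde F5. Addition of 2-methylprop-1-enylmagnesium bromide (2.2 equiv, THF, 0 °C) gives racemic 2-(1-hydroxy-3-methylbut-2-en-1-yl)-3,5-bis(methoxymethoxy)phenol F6. PPTS (cat.) in toluene at 50 °C dehydrates F6 to the o-quinone methide, which closes by oxa-6π electrocyclization, and the route is rejoined at 11.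

Step 12. The o-hydroxyaryl enaminone may close to the chromone before it adds to the quinone, the adduct may close through the ring A hydroxyl, or hydroquinone–quinone redox exchange may consume material. The fallback blocks the ring A hydroxyl so that only the benzofuran annulation is possible. It sets out from 16: TBSOTf/2,6-lutidine gives 1-{5-[(tert-butyldimethylsilyl)oxy]-2,2-dimethyl-7-[(2-methylbut-3-yn-2-yl)oxy]-2H-chromen-6-yl}ethan-1-one F7. N,N-Dimethylformamide dimethyl acetal gives the silyl-protected (E)-enaminone F8. Reaction with 21 in AcOH gives the silyl-protected benzofuran-3-yl ketone F9, and Bu4NF in THF removes the silyl group to rejoin the route at 23.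

Further compounds
F1 | step 13 | 1-{5-(methoxymethoxy)-2,2-dimethyl-7-[(2-methylbut-3-yn-2-yl)oxy]-2H-chromen-6-yl}ethan-1-one | CC(=O)c1c(OC(C)(C)C#C)cc2OC(C)(C)C=Cc2c1OCOC
F2 | step 13 | 1-{5-(methoxymethoxy)-2,2-dimethyl-7-[(2-methylbut-3-yn-2-yl)oxy]-2H-chromen-6-yl}-3,3-bis(methylsulfanyl)prop-2-en-1-one | CSC(SC)=CC(=O)c1c(OC(C)(C)C#C)cc2OC(C)(C)C=Cc2c1OCOC
F3 | step 13 | 2-(methylsulfanyl)benzofuran-3-yl ketone, ring A 5-OMOM (analogue of 23 with SMe at furan C2) | O=C(c1c(SC)oc2c1cc(O)c1OC(C)(C)C=Cc12)c1c(OC(C)(C)C#C)cc2OC(C)(C)C=Cc2c1OCOC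
F4 | step 13 | 2-(methylsulfanyl)benzofuran-3-yl ketone, ring A hydroxyl free | O=C(c1c(SC)oc2c1cc(O)c1OC(C)(C)C=Cc12)c1c(OC(C)(C)C#C)cc2OC(C)(C)C=Cc2c1O
F5 | step 4 | 2-hydroxy-4,6-bis(methoxymethoxy)benzaldehyde | COCOc1cc(O)c(C=O)c(OCOC)c1
F6 | step 4 | 2-(1-hydroxy-3-methylbut-2-en-1-yl)-3,5-bis(methoxymethoxy)phenol (racemic) | COCOc1cc(O)c(C(O)C=C(C)C)c(OCOC)c1
F7 | step 12 | 1-{5-[(tert-butyldimethylsilyl)oxy]-2,2-dimethyl-7-[(2-methylbut-3-yn-2-yl)oxy]-2H-chromen-6-yl}ethan-1-one | CC(=O)c1c(OC(C)(C)C#C)cc2OC(C)(C)C=Cc2c1O[Si](C)(C)C(C)(C)C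
F8 | step 12 | (E)-1-{5-[(tert-butyldimethylsilyl)oxy]-2,2-dimethyl-7-[(2-methylbut-3-yn-2-yl)oxy]-2H-chromen-6-yl}-3-(dimethylamino)prop-2-en-1-one | CN(C)/C=C/C(=O)c1c(OC(C)(C)C#C)cc2OC(C)(C)C=Cc2c1O[Si](C)(C)C(C)(C)C
F9 | step 12 | benzofuran-3-yl ketone, ring A 5-O-TBS (silyl ether of 23) | O=C(c1coc2c1cc(O)c1OC(C)(C)C=Cc12)c1c(OC(C)(C)C#C)cc2OC(C)(C)C=Cc2c1O[Si](C)(C)C(C)(C)C
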